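(The numbers in the tables are simulated from invented constants.)

Why did the amber run, with the larger charge of Q, give at its last reading a smaller share of that charge than the teal run?

| flask | Q | J | time |
|---|---|---|---|
| teal | 250 mM | 2.50 mM |  |
| grey | 250 mM | 5.00 mM |  |
| amber | 750 mM | 2.50 mM |  |
| violet | 130 mM | 2.50 mM | 8.7 h |

| teal run: time / h | teal run: [L] / mM | grey run: time / h | grey run: [L] / mM | amber run: time / h | amber run: [L] / mM |
|---|---|---|---|---|---|
| 1.4 | 35.4 | 1.4 | 65.2 | 1.4 | 77.4 |
| 2.9 | 56.9 | 2.9 | 95.5 | 2.9 | 106.7 |
| 4.3 | 67.4 | 4.3 | 110.7 | 4.3 | 122.1 |
| 5.8 | 71.9 | 5.8 | 117.1 | 5.8 | 130.1 |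
| 7.2 | 78.7 | 7.2 | 120.2 | 7.2 | 134.7 |
| 8.7 | 80.9 | 8.7 | 121.0 | 8.7 | 135.8 |

(scatter of a reading: 1 mM)

- how the opening rate goes with [Q] round the charge of the teal run: the exponent of the rate at two percent of Q gone to L (one fixed amount of L, the same in the runs compared)
- how the opening rate goes with [J] round the charge of the teal run: the exponent of the rate at two percent of Q gone to L
- L in the violet run at 8.7 h, as a share of the Q charged

The last teal reading held 32.4% of the charge and the last amber reading 18.1%, which is less. First-order steps in cQ at one cJ give one share from any charge, so I supposed a second route for Q, without J, that goes with the square of cQ.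

Did the route through J gain from more J? The grey run, with twice the cJ of the teal run, ended at 48.4%, a larger share, and its first reading was 1.84 times the teal one. I therefore took the rate of L as first order in cJ and kept first order in cQ as a supposition.

What, then, orders the loss of Q? On this picture each Q lost becomes L with the share cx/(cx+cQ). I assumed that two charges at one cJ reach about the same cQ by the last reading; integrated, they then differ in L by cx·ln((cx+larger charge)/(cx+smaller charge)). Amber and teal differ by 54.9 mM. A first pass with the plain charge ratio gave 50.0 mM, and putting that back gave 56.0 mM. This is cx, the crossover concentration: the cQ at which the two routes take Q equally fast. On this picture, the loss of Q is pseudo-first-order in cQ well below cx and close to second order well above it.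

The violet charge stands above cx, so the second route leads there at the opening. The same difference taken down from the last teal reading gave me 53.0 mM, or 40.8% of the violet charge.

The forecast stood on other grounds: “That points to a dying catalyst, not equilibrium.” It gave an order of 0.85 in cQ, an order of 1.05 in cJ and a violet share of 36%, which is lower than mine.

The flask gave 41.4% in the violet run, with orders 1.0 in cQ and 1.1 in cJ. With the same amount of L made, the amber rate stood at 3.0 times the teal rate.

    J + Q → L + J (59.40 /M/h)
    L → Xo (0.02113 /h)
    2 Q → Ky (1.008 /M/h)

In the violet run, cx puts the share of Q going to L at the opening at 30.1%. For the grey run, the same picture takes cx up with cJ to 112 mM, and the two routes carried down to a cQ of zero give cg·ln(1+charge/cg), or 131 mM, which lies above the last grey reading of 121.0 mM.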